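**Plan**

1. Cuts: (a) C-2–C-1' between ring C and ring B, giving a benzyl-protected 5,7-dihydroxychromone and an arylboronic acid; (b) the acyl–aryl bond C-4–C-4a of the 2,2-dimethylchromanone (ring D), giving a 3-aryloxy-3-methylbutanoic acid; (c) the tert-alkyl aryl ether O-1–C-2 of ring D, giving a phenol and 3-chloro-3-methylbut-1-yne.
2. Feature used: in ring D the carbonyl carbon C-4 is tied through C-3 and C-2 to the ring-B oxygen O-1, and C-4a is the only free ring carbon ortho to O-1; an acyl group hung on O-1 can reach no other carbon, and O-1 activates exactly that one.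
3. Helpers: a benzyl ether keeps the second catechol oxygen (the later 8-OH) apart from O-1, and bromine para to O-1 blocks that position during the acylation and then becomes the boron handle; both are gone at the end.
4. Forward order: ring B is bought; the side chain is built on O-1 (steps 1–3); ring D is closed on the achiral fragment (step 4); Br is exchanged for B(OH)2 (step 5); rings A and C come as the chromone (step 6) and are joined to rings B and D in step 7; debenzylation follows (step 8).
5. Stereochemistry: the only stereocentre, C-2 (S), is set in step 7 by ligand-controlled conjugate addition of the arylboronic acid to the chromone under a chiral divalent palladium catalyst; step 8 is neutral and leaves it untouched.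

Key step: step 4

Remark: the (R)-configured PyOx ligand is assumed to deliver the aryl group to the chromone with the same facial sense as in the cyclic-enone series, which corresponds to 2S; the sense is to be confirmed on the first sample.

**Route**

Step 1
Reactants: 1 2-(benzyloxy)-4-bromophenol; 2 3-chloro-3-methylbut-1-yne
Product: 3 2-(benzyloxy)-4-bromo-1-[(2-methylbut-3-yn-2-yl)oxy]benzene
Conditions: DBU, CuCl2·2H2O (cat.), MeCN, 0 °C
Reagents that add atoms: none
Why: Copper-catalysed propargylic substitution of the tertiary chloride (through its copper acetylide) O-alkylates the phenoxide at the tertiary carbon, the standard entry to 1,1-dimethylpropargyl aryl ethers, and leaves the aryl bromide and the benzyl ether untouched.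

Step 2
Reactants: 3 2-(benzyloxy)-4-bromo-1-[(2-methylbut-3-yn-2-yl)oxy]benzene
Product: 5 3-[2-(benzyloxy)-4-bromophenoxy]-3-methylbutanal, via alkenyldicyclohexylborane 4 (not isolated)
Conditions: BH3·SMe2, cyclohexene, THF, 0 °C (gives (c-C6H11)2BH); then 3, 0 °C to rt; then H2O2, pH 7 phosphate buffer, 0 °C
Reagents that add atoms: dicyclohexylborane, B(C1CCCCC1)C1CCCCC1 (boron and cyclohexyl groups stay only in 4); hydrogen peroxide, OO (oxygen of the aldehyde)
Why: Hydroboration–oxidation of a terminal alkyne: the bulky dialkylborane places boron on the terminal carbon, and buffered peroxide oxidation of the alkenylborane gives the aldehyde through its enol, the neutral pH limiting β-elimination of the aryloxide.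

Step 3
Reactants: 5 3-[2-(benzyloxy)-4-bromophenoxy]-3-methylbutanal
Product: 6 3-[2-(benzyloxy)-4-bromophenoxy]-3-methylbutanoic acid
Conditions: NaClO2, NaH2PO4, 2-methyl-2-butene, t-BuOH/H2O, rt
Reagents that add atoms: sodium chlorite, [Na+].[O-]Cl=O
Why: Pinnick oxidation takes the aldehyde to the acid under mildly acidic conditions that spare both aryl ethers, the alkene scavenger removing hypochlorous acid before it can chlorinate the ring.

Step 4
Reactants: 6 3-[2-(benzyloxy)-4-bromophenoxy]-3-methylbutanoic acid
Product: 8 8-(benzyloxy)-6-bromo-2,2-dimethylchroman-4-one, via acid chloride 7 (not isolated)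
Conditions: (COCl)2, DMF (cat.), CH2Cl2, 0 °C to rt; then SnCl4, CH2Cl2, −78 to 0 °C
Reagents that add atoms: oxalyl chloride, ClC(=O)C(=O)Cl (its chlorine stays only in 7)
Why: The acid chloride, activated by SnCl4 as an acylium-type electrophile, attacks the ring carbon ortho to the ether oxygen, and loss of a proton restores the aromatic ring (electrophilic aromatic substitution). The closest known reaction type is the intramolecular Friedel–Crafts acylation of 3-aryloxypropanoyl chlorides to chroman-4-ones. Ring D closes in the 6-exo mode at the acyl carbon, helped by the geminal methyl groups on the tether (Thorpe–Ingold effect). No stereocentre is formed. The step needs acylation ortho to the ether oxygen and survival of the benzyl ether and the tert-alkyl aryl ether: the four-atom tether from that oxygen reaches only this carbon, bromine blocks the para position, and a mild Lewis acid at low temperature is chosen to spare both ethers.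

Step 5
Reactants: 8 8-(benzyloxy)-6-bromo-2,2-dimethylchroman-4-one
Product: 9 [8-(benzyloxy)-2,2-dimethyl-4-oxochroman-6-yl]boronic acid
Conditions: B2(OH)4, Pd(OAc)2 (cat.), XPhos, KOAc, EtOH, 80 °C
Reagents that add atoms: tetrahydroxydiboron, OB(O)B(O)O
Why: Palladium-catalysed borylation of the aryl bromide with tetrahydroxydiboron (Miyaura-type borylation) gives the boronic acid directly, acetate being too weak a base to enolise the ketone or drive biaryl coupling.

Step 6
Reactants: 10 5,7-dihydroxy-4H-chromen-4-one
Product: 11 5,7-bis(benzyloxy)-4H-chromen-4-one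
Conditions: BnBr, K2CO3, DMF, 70 °C
Reagents that add atoms: benzyl bromide, BrCc1ccccc1
Why: Williamson ether synthesis benzylates both the acidic 7-OH and the hydrogen-bonded 5-OH, which would otherwise chelate the palladium catalyst of step 7.

Step 7
Reactants: 9 [8-(benzyloxy)-2,2-dimethyl-4-oxochroman-6-yl]boronic acid; 11 5,7-bis(benzyloxy)-4H-chromen-4-one
Product: 12 (2S)-5,7-bis(benzyloxy)-2-[8-(benzyloxy)-2,2-dimethyl-4-oxochroman-6-yl]chroman-4-one
Conditions: Pd(OCOCF3)2 (5 mol%), (R)-t-BuPyOx (6 mol%), NH4PF6 (30 mol%), H2O (5 equiv), ClCH2CH2Cl, 60 °C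
Reagents that add atoms: none
Why: Asymmetric conjugate addition of an arylboronic acid to a chromone: the cationic aryl–palladium species formed by transmetalation inserts the C-2=C-3 bond, water protonates the palladium enolate, and the tert-butyl group of the PyOx ligand differentiates the enone faces so that the (R)-ligand should give 2S.

Step 8
Reactants: 12 (2S)-5,7-bis(benzyloxy)-2-[8-(benzyloxy)-2,2-dimethyl-4-oxochroman-6-yl]chroman-4-one
Product: 13 (2S)-5,7-dihydroxy-2-(8-hydroxy-2,2-dimethyl-4-oxochroman-6-yl)chroman-4-one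
Conditions: H2 (1 atm), Pd/C, EtOAc/MeOH, rt
Reagents that add atoms: none
Why: Catalytic hydrogenolysis removes the three benzyl aryl ethers under neutral conditions, which avoids the base-induced opening of ring C to the chalcone that would racemise C-2, while the two electron-rich aryl ketones and the C-2–O bond should react much more slowly.

**Compound list**

1 | 2-(benzyloxy)-4-bromophenol | Oc1ccc(Br)cc1OCc1ccccc1 | starting material
2 | 3-chloro-3-methylbut-1-yne | C#CC(C)(C)Cl | starting material
3 | 2-(benzyloxy)-4-bromo-1-[(2-methylbut-3-yn-2-yl)oxy]benzene | C#CC(C)(C)Oc1ccc(Br)cc1OCc1ccccc1 | intermediate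
4 | (E)-{3-[2-(benzyloxy)-4-bromophenoxy]-3-methylbut-1-en-1-yl}dicyclohexylborane | B(/C=C/C(C)(C)Oc1ccc(Br)cc1OCc1ccccc1)(C1CCCCC1)C1CCCCC1 | intermediate
5 | 3-[2-(benzyloxy)-4-bromophenoxy]-3-methylbutanal | O=CCC(C)(C)Oc1ccc(Br)cc1OCc1ccccc1 | intermediate
6 | 3-[2-(benzyloxy)-4-bromophenoxy]-3-methylbutanoic acid | OC(=O)CC(C)(C)Oc1ccc(Br)cc1OCc1ccccc1 | intermediate
7 | 3-[2-(benzyloxy)-4-bromophenoxy]-3-methylbutanoyl chloride | ClC(=O)CC(C)(C)Oc1ccc(Br)cc1OCc1ccccc1 | intermediate
8 | 8-(benzyloxy)-6-bromo-2,2-dimethylchroman-4-one | CC1(C)CC(=O)c2cc(Br)cc(OCc3ccccc3)c2O1 | intermediate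
9 | [8-(benzyloxy)-2,2-dimethyl-4-oxochroman-6-yl]boronic acid | CC1(C)CC(=O)c2cc(B(O)O)cc(OCc3ccccc3)c2O1 | intermediate
10 | 5,7-dihydroxy-4H-chromen-4-one | O=c1ccoc2cc(O)cc(O)c12 | starting material
11 | 5,7-bis(benzyloxy)-4H-chromen-4-one | O=c1ccoc2cc(OCc3ccccc3)cc(OCc3ccccc3)c12 | intermediate
12 | (2S)-5,7-bis(benzyloxy)-2-[8-(benzyloxy)-2,2-dimethyl-4-oxochroman-6-yl]chroman-4-one | CC1(C)CC(=O)c2cc([C@@H]3CC(=O)c4c(OCc5ccccc5)cc(OCc5ccccc5)cc4O3)cc(OCc5ccccc5)c2O1 | intermediate
13 | (2S)-5,7-dihydroxy-2-(8-hydroxy-2,2-dimethyl-4-oxochroman-6-yl)chroman-4-one | CC1(C)CC(=O)c2cc([C@@H]3CC(=O)c4c(O)cc(O)cc4O3)cc(O)c2O1 | target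

**Count and risks**

Total steps: 8. Longest linear sequence: 7 (steps 1, 2, 3, 4, 5, 7, 8); step 6 is the one-step side branch.

Step 7 (conjugate addition). What may go wrong: insertion of the electron-rich, peri-substituted chromone is slow, so that protodeboronation of 9 wins, or the ligand discriminates the faces poorly. Fallback (stereoconvergent, enzymatic), setting out from 9 and 11 and rejoining at 13:
- The addition is run without chiral control (Pd(OCOCF3)2, 2,2'-bipyridine, aqueous ClCH2CH2Cl, 60 °C) to give racemic 5,7-bis(benzyloxy)-2-[8-(benzyloxy)-2,2-dimethyl-4-oxochroman-6-yl]chroman-4-one F1.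
- Hydrogenolysis (H2, Pd/C) gives racemic 5,7-dihydroxy-2-(8-hydroxy-2,2-dimethyl-4-oxochroman-6-yl)chroman-4-one F2.
- Ring C is opened with aqueous KOH and the solution acidified cold to give the chalcone (E)-1-(2,4,6-trihydroxyphenyl)-3-(8-hydroxy-2,2-dimethyl-4-oxochroman-6-yl)prop-2-en-1-one F3.
- A chalcone isomerase (an intramolecular lyase), in buffer near pH 6.5 where the uncatalysed closure is slow, should then close ring C to the 2S isomer only. Both enantiomers of F2 are thus funnelled through achiral F3 into 13. The enzyme would have to accept the fused ring D in its ring-B pocket, which needs screening.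

Step 4 (ring closure). What may go wrong: acylation of the bromine-deactivated ring is too slow under a Lewis acid mild enough for the benzyl ether, or the benzyl or tert-alkyl ether is cleaved. Fallback, setting out from 6 and rejoining at 8: the acid chloride 7 is treated with excess AlCl3 (CH2Cl2, 0 °C to rt), the classical forcing conditions for halogenated 3-aryloxypropanoyl chlorides, deliberately accepting loss of the benzyl group, to give 6-bromo-8-hydroxy-2,2-dimethylchroman-4-one F4. Re-benzylation (BnBr, K2CO3, DMF) returns to 8.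

Step 2 (hydroboration–oxidation). What may go wrong: β-elimination of the aryloxide from the β-aryloxy aldehyde during oxidative work-up or handling, and incomplete hydroboration next to the quaternary carbon. Fallback, setting out from 3 and rejoining at 6:
- Semi-hydrogenation (H2, Pd/CaCO3 poisoned with Pb(OAc)2, quinoline) gives 2-(benzyloxy)-4-bromo-1-[(2-methylbut-3-en-2-yl)oxy]benzene F5.
- Hydroboration–oxidation (9-BBN, THF; then H2O2, NaOH) gives 3-[2-(benzyloxy)-4-bromophenoxy]-3-methylbutan-1-ol F6.
- Oxidation with TEMPO (cat.) and PhI(OAc)2 in MeCN/H2O takes the alcohol to acid 6 without the aldehyde being isolated.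

Further compounds
F1 | step 7 | racemic 5,7-bis(benzyloxy)-2-[8-(benzyloxy)-2,2-dimethyl-4-oxochroman-6-yl]chroman-4-one | CC1(C)CC(=O)c2cc(C3CC(=O)c4c(OCc5ccccc5)cc(OCc5ccccc5)cc4O3)cc(OCc5ccccc5)c2O1
F2 | step 7 | racemic 5,7-dihydroxy-2-(8-hydroxy-2,2-dimethyl-4-oxochroman-6-yl)chroman-4-one | CC1(C)CC(=O)c2cc(C3CC(=O)c4c(O)cc(O)cc4O3)cc(O)c2O1
F3 | step 7 | (E)-1-(2,4,6-trihydroxyphenyl)-3-(8-hydroxy-2,2-dimethyl-4-oxochroman-6-yl)prop-2-en-1-one | CC1(C)CC(=O)c2cc(/C=C/C(=O)c3c(O)cc(O)cc3O)cc(O)c2O1
F4 | step 4 | 6-bromo-8-hydroxy-2,2-dimethylchroman-4-one | CC1(C)CC(=O)c2cc(Br)cc(O)c2O1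
F5 | step 2 | 2-(benzyloxy)-4-bromo-1-[(2-methylbut-3-en-2-yl)oxy]benzene | C=CC(C)(C)Oc1ccc(Br)cc1OCc1ccccc1
F6 | step 2 | 3-[2-(benzyloxy)-4-bromophenoxy]-3-methylbutan-1-ol | OCCC(C)(C)Oc1ccc(Br)cc1OCc1ccccc1
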